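**Retrosynthetic overview**
1. C8–CH2 bond, made last and without protecting groups: 11 ⇒ (+)-catechin 8 + the ring D ortho-quinone methide 10 (from 7, CH2O, Me2NH).
2. Key disconnection, the aryl O–CH3 bond of ring D: 7 ⇒ free triphenol 5. This C–O bond is made site-selectively at the hindered, chelated O-2 by a copper-templated methyl transfer (new).
3. Aryl–acyl bond: 5 ⇒ symmetric 2-methylphloroglucinol 3 + (R)-2-methylbutanoic acid 2.
4. 2 ⇒ tiglic acid 1 by asymmetric hydrogenation, which sets the side-chain centre. C-2 and C-3 of the flavan come with 8.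
5. Ring order: no ring is built. Rings A, B and C arrive intact in 8 and ring D arrives in 3.

Assumption: the SMILES decodes to the (2R,3S)-flavan-3-ol, i.e. (+)-catechin substituted at C8, and to an (R)-2-methylbutanoyl group. 2-Methylbenzene-1,3,5-triol is taken as a catalogue chemical. Ring D of 5 is numbered C-1 (acyl), O-2, C-3 (methyl), O-4, C-5 (H), O-6.

**Step 1**
Reactants: 1 tiglic acid
Product: 2 (R)-2-methylbutanoic acid
Conditions: H2 (4 atm), Ru(OAc)2[(R)-H8-BINAP] (0.5 mol %), MeOH, 20 °C, 12 h
Reagents that add atoms: none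
Why: Noyori-type asymmetric hydrogenation of an α,β-unsaturated acid, in which the carboxylate binds ruthenium so that H2 reaches one alkene face inside the pocket of the (R)-ligand, setting the (R) centre in about 95–97% ee (the (S)-ligand gives the (S)-acid).

**Step 2**
Reactants: 2 (R)-2-methylbutanoic acid, 3 2-methylbenzene-1,3,5-triol
Product: 5 (R)-2-methyl-1-(2,4,6-trihydroxy-3-methylphenyl)butan-1-one, via acid chloride 4 (not isolated)
Conditions: (COCl)2 (1.05 equiv), DMF (cat.), CH2Cl2, 0 °C to rt; then 3, AlCl3 (3.5 equiv), CH2Cl2/MeNO2, 0 °C to rt; 1 M HCl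
Reagents that add atoms: none
Why: Friedel–Crafts acylation, in which the two free ring positions of 3 are equivalent so only one ketone can form, the first acyl group deactivates the ring against a second, and base-free chloride formation plus low temperature keep the α-centre from enolising.

**Step 3 (key step)**
Reactants: 5 (R)-2-methyl-1-(2,4,6-trihydroxy-3-methylphenyl)butan-1-one
Product: 7 (R)-1-(4,6-dihydroxy-2-methoxy-3-methylphenyl)-2-methylbutan-1-one, via copper chelate 6 (not isolated)
Conditions: Cu(OAc)2 (1.0 equiv), pyridine (3 equiv), 4 Å MS, DCE, rt, 30 min; then MeB(OH)2 (2 equiv, in portions), Cu(OAc)2 (1.2 equiv), N2, 50 °C, 12 h; 1 M HCl wash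
Reagents that add atoms: methylboronic acid, CB(O)O
Why: Proposed new method: chelate-directed Chan–Lam O-methylation of a free triphenol, in which, with no base strong enough to ionise O-4, Cu(OAc)2 is taken up by the 2-acylphenol unit as a six-membered O,O-chelate that sits at O-2 rather than O-6 because the C-3 methyl buttresses O-2 toward the carbonyl oxygen while the sec-butyl group then faces the unbuttressed O-6; MeB(OH)2 transmetalates, a second Cu(OAc)2 oxidises the methylcopper species from divalent to trivalent copper, and C–O reductive elimination can reach only the copper-bound O-2, so the usual SN2 order (acidic para O-4 first) is inverted, and the chelated ketone behaves as a vinylogous carboxylate that does not enolise, so the (R) centre holds; closest known reaction type: Chan–Lam O-methylation of simple monophenols with methylboronic acid, where site selection among several free phenols through substrate chelation has not been shown.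

**Step 4**
Reactants: 7 (R)-1-(4,6-dihydroxy-2-methoxy-3-methylphenyl)-2-methylbutan-1-one, 8 (+)-catechin
Product: 11 (2R)-1-(3-{[(2R,3S)-2-(3,4-dihydroxyphenyl)-3,5,7-trihydroxychroman-8-yl]methyl}-2,4-dihydroxy-6-methoxy-5-methylphenyl)-2-methylbutan-1-one, via Mannich base 9 (not isolated), via quinone methide 10 (not isolated)
Conditions: 37% aq. CH2O (1.0 equiv), 40% aq. Me2NH (1.0 equiv), EtOH, rt, 2 h; volatiles off; then 8 (3 equiv), AcOH (3 equiv), EtOH/H2O 4:1, Ar, 70 °C, 8 h; Sephadex LH-20, then RP-HPLC
Reagents that add atoms: formaldehyde, C=O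
Why: Mannich reaction at the only free ring D carbon, followed by loss of Me2NH to the ortho-quinone methide 10 and its Michael-type Friedel–Crafts capture by the most nucleophilic carbon of free catechin (C8 of ring A), while the acetic acid buffer under argon leaves C-2, C-3 and the side-chain centre untouched.

**Compound list**
1 | tiglic acid, (E)-2-methylbut-2-enoic acid | C/C=C(\C)C(=O)O | starting material
2 | (R)-2-methylbutanoic acid | CC[C@@H](C)C(=O)O | intermediate
3 | 2-methylbenzene-1,3,5-triol (2-methylphloroglucinol) | Cc1c(O)cc(O)cc1O | starting material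
4 | (R)-2-methylbutanoyl chloride | CC[C@@H](C)C(=O)Cl | intermediate
5 | (R)-2-methyl-1-(2,4,6-trihydroxy-3-methylphenyl)butan-1-one | CC[C@@H](C)C(=O)c1c(O)cc(O)c(C)c1O | intermediate
6 | copper chelate of 5: deprotonated at O-2, bound to divalent copper through O-2 and the ketone oxygen, acetate as second anion (pyridine ligands omitted, written as ions) | CC[C@@H](C)C(=O)c1c(O)cc(O)c(C)c1[O-].[Cu+2].CC(=O)[O-] | intermediate
7 | (R)-1-(4,6-dihydroxy-2-methoxy-3-methylphenyl)-2-methylbutan-1-one | CC[C@@H](C)C(=O)c1c(O)cc(O)c(C)c1OC | intermediate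
8 | (+)-catechin, (2R,3S)-2-(3,4-dihydroxyphenyl)chroman-3,5,7-triol | Oc1cc(O)c2c(c1)O[C@H](c1ccc(O)c(O)c1)[C@@H](O)C2 | starting material
9 | (R)-1-{3-[(dimethylamino)methyl]-2,4-dihydroxy-6-methoxy-5-methylphenyl}-2-methylbutan-1-one | CC[C@@H](C)C(=O)c1c(O)c(CN(C)C)c(O)c(C)c1OC | intermediate
10 | 5-hydroxy-3-methoxy-2-methyl-6-methylidene-4-[(2R)-2-methylbutanoyl]cyclohexa-2,4-dien-1-one | CC[C@@H](C)C(=O)C1=C(O)C(=C)C(=O)C(C)=C1OC | intermediate
11 | (2R)-1-(3-{[(2R,3S)-2-(3,4-dihydroxyphenyl)-3,5,7-trihydroxychroman-8-yl]methyl}-2,4-dihydroxy-6-methoxy-5-methylphenyl)-2-methylbutan-1-one | CC[C@@H](C)C(=O)c1c(O)c(Cc2c(O)cc(O)c3c2O[C@H](c2ccc(O)c(O)c2)[C@@H](O)C3)c(O)c(C)c1OC | target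

**Total step count:** 4. **Longest linear sequence:** 4 (1 → 2 → 5 → 7 → 11).

**Three steps most likely to fail**

*Step 3 (the new step).*
- Failure modes: the methyl may land on O-4 through a monodentate phenoxide, or on O-6 through the other chelate. A second methylation may follow, or divalent copper may oxidise the electron-rich ring.
- Check: an NOE between OCH3 and the aryl CH3 identifies 7. The O-6 isomer shows an NOE from OCH3 to the aryl H instead.
- Fallback (known chemistry): it sets out from 5 and comes back at 7. MOMCl (2.1 equiv) and i-Pr2NEt in CH2Cl2 at 0 °C cap the two non-chelated phenols and give (R)-1-[2-hydroxy-4,6-bis(methoxymethoxy)-3-methylphenyl]-2-methylbutan-1-one F1. A neutral Mitsunobu methylation (MeOH, PPh3, DIAD, THF) of the remaining chelated O-2–H gives (R)-1-[2-methoxy-4,6-bis(methoxymethoxy)-3-methylphenyl]-2-methylbutan-1-one F2. HCl in MeOH at 40 °C removes both acetals and returns 7. The cost is two extra steps.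

*Step 4.*
- Failure modes: free catechin is expected to give C8 over C6 only by about 3:1. Double alkylation of 8 and the symmetric ring D dimer can cut the yield further.
- Fallback: it sets out from 8 and comes back at 11, replacing kinetic preference with a nucleophile that is known to react at C8. BnBr and K2CO3 in DMF convert 8 into 5,7,3',4'-tetra-O-benzyl-(+)-catechin F3, whose electrophilic substitutions go to C8. The Mannich base 9, made from 7 as in step 4 but isolated, is ionised with TFA in CH2Cl2 at 40 °C in the presence of F3 to give the 5,7,3',4'-tetra-O-benzyl ether of the target F4. Hydrogenolysis (H2, Pd(OH)2/C, THF/MeOH) then gives 11.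

*Step 2.*
- Failure mode: the aluminium-bound ketone or the acylium ion may partly racemise, and the resulting side-chain epimer of 11 would be hard to remove.
- Fallback: it sets out from 3 and comes back at 5, and it sets the centre by resolution instead of carrying it through the acylation. Commercial racemic 2-methylbutanoyl chloride and AlCl3 under forcing conditions give racemic 2-methyl-1-(2,4,6-trihydroxy-3-methylphenyl)butan-1-one F5. Preparative chiral SFC on an amylose phase delivers 5 and leaves (S)-2-methyl-1-(2,4,6-trihydroxy-3-methylphenyl)butan-1-one F6, which is discarded. Step 1 is then not needed.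

**Further compounds**
F1 | step 3 | (R)-1-[2-hydroxy-4,6-bis(methoxymethoxy)-3-methylphenyl]-2-methylbutan-1-one | CC[C@@H](C)C(=O)c1c(OCOC)cc(OCOC)c(C)c1O
F2 | step 3 | (R)-1-[2-methoxy-4,6-bis(methoxymethoxy)-3-methylphenyl]-2-methylbutan-1-one | CC[C@@H](C)C(=O)c1c(OCOC)cc(OCOC)c(C)c1OC
F3 | step 4 | 5,7,3',4'-tetra-O-benzyl-(+)-catechin | C(Oc1cc(OCc2ccccc2)c2c(c1)O[C@H](c1ccc(OCc3ccccc3)c(OCc3ccccc3)c1)[C@@H](O)C2)c1ccccc1
F4 | step 4 | 5,7,3',4'-tetra-O-benzyl ether of the target | CC[C@@H](C)C(=O)c1c(O)c(Cc2c(OCc3ccccc3)cc(OCc3ccccc3)c3c2O[C@H](c2ccc(OCc4ccccc4)c(OCc4ccccc4)c2)[C@@H](O)C3)c(O)c(C)c1OC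
F5 | step 2 | racemic 2-methyl-1-(2,4,6-trihydroxy-3-methylphenyl)butan-1-one | CCC(C)C(=O)c1c(O)cc(O)c(C)c1O
F6 | step 2 | (S)-2-methyl-1-(2,4,6-trihydroxy-3-methylphenyl)butan-1-one | CC[C@H](C)C(=O)c1c(O)cc(O)c(C)c1O
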